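## Retrosynthetic overview

1. The target is a 2-chloro-3-hydroxy-7-methoxyphenanthrene (rings A, B, C) whose C4 carries phenol ring E and whose C6 carries chlorophenol ring D; an ArCH2–CH2Ar bridge ties D and E into a 12-membered ring. The end game is hydrogenation of a bridge alkene, then BCl3 removal of three isopropyl ethers.
2. Key disconnection: the bridge C–C bond and the phenanthrene C9=C10 bond are both opened to pairs of formyl groups, giving an open quateraryl tetraaldehyde E–A–C–D. One twofold McMurry coupling closes ring B and then the 12-membered ring.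
3. Enabling feature: C4 and C6 flank the bay carbon C5, and in an idealised planar phenanthrene their exocyclic bonds are parallel and about 3.6 Å apart. Once ring B exists, rings E and D are stacked face to face, with the ring E carbon meta to the biaryl bond and the ring D carbon ortho to it within bridging distance; every other pairing of the four formyl groups would give a meta- or para-bridged ring of 8 or 9 atoms.
4. The tetraaldehyde comes from three Suzuki couplings (E–A at an iodide, D–C at a bromide, A–C last at a triflate) of four benzaldehydes that already carry every oxygen, chlorine and formyl carbon.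
5. Ring order: rings A, C, D and E are bought as benzene rings; ring B and then the macrocycle are both formed in the key step.

Key step: step 13

Remark: the target is drawn without any stereodescriptor, so the twisted 12-membered ring is taken as stereochemically undefined (racemic or mobile) and no control of its sense of twist is planned.

## Route

Step 1
Reactants: 1 5-chloro-2,4-dihydroxybenzaldehyde
Product: 2 5-chloro-2-hydroxy-4-isopropoxybenzaldehyde
Conditions: 2-bromopropane (1.2 equiv), K2CO3 (1.05 equiv), DMF, 60 °C
Reagents that add atoms: 2-bromopropane, CC(C)Br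
Why: Williamson ether synthesis; the 2-OH is held in a hydrogen bond to the formyl group, so with one equivalent of base only the more acidic 4-OH should be alkylated.

Step 2
Reactants: 2 5-chloro-2-hydroxy-4-isopropoxybenzaldehyde
Product: 3 5-chloro-2-hydroxy-3-iodo-4-isopropoxybenzaldehyde
Conditions: N-iodosuccinimide, TFA (cat.), MeCN, rt
Reagents that add atoms: N-iodosuccinimide, O=C1CCC(=O)N1I
Why: Electrophilic aromatic iodination; C3 is the only free position ortho to both oxygen substituents (C5 carries chlorine, C6 is meta to both), so the iodine should enter between hydroxyl and isopropoxy.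

Step 3
Reactants: 4 3-bromo-4-hydroxybenzaldehyde
Product: 5 3-bromo-4-isopropoxybenzaldehyde
Conditions: 2-bromopropane, K2CO3, DMF, 60 °C
Reagents that add atoms: 2-bromopropane, CC(C)Br
Why: Williamson ether synthesis on the only phenol present.

Step 4
Reactants: 5 3-bromo-4-isopropoxybenzaldehyde
Product: 6 4-isopropoxy-3-(4,4,5,5-tetramethyl-1,3,2-dioxaborolan-2-yl)benzaldehyde
Conditions: bis(pinacolato)diboron, PdCl2(dppf), KOAc, 1,4-dioxane, 90 °C
Reagents that add atoms: bis(pinacolato)diboron, CC1(C)OB(B2OC(C)(C)C(C)(C)O2)OC1(C)C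
Why: Miyaura borylation of an aryl bromide; the aldehyde and the ether are inert to PdCl2(dppf)/KOAc.

Step 5
Reactants: 3 5-chloro-2-hydroxy-3-iodo-4-isopropoxybenzaldehyde; 6 4-isopropoxy-3-(4,4,5,5-tetramethyl-1,3,2-dioxaborolan-2-yl)benzaldehyde
Product: 7 5-chloro-3-(5-formyl-2-isopropoxyphenyl)-2-hydroxy-4-isopropoxybenzaldehyde
Conditions: Pd(OAc)2, SPhos, K3PO4, toluene/H2O, 70 °C
Reagents that add atoms: none
Why: Suzuki–Miyaura coupling; the C–I bond should add to zerovalent palladium far faster than the electron-rich C–Cl bond para to the phenoxide, and SPhos copes with the di-ortho-substituted iodide, giving the ring E–ring A bond.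

Step 6
Reactants: 7 5-chloro-3-(5-formyl-2-isopropoxyphenyl)-2-hydroxy-4-isopropoxybenzaldehyde
Product: 8 4-chloro-6-formyl-2-(5-formyl-2-isopropoxyphenyl)-3-isopropoxyphenyl trifluoromethanesulfonate
Conditions: Tf2O, pyridine, CH2Cl2, 0 °C
Reagents that add atoms: triflic anhydride, O=S(=O)(OS(=O)(=O)C(F)(F)F)C(F)(F)F
Why: O-sulfonylation (triflate formation) turns the ring A hydroxyl ortho to the formyl group into the leaving group for the last biaryl coupling.

Step 7
Reactants: 9 2-bromo-3-hydroxybenzaldehyde
Product: 10 2-bromo-6-chloro-3-hydroxybenzaldehyde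
Conditions: N-chlorosuccinimide (1.0 equiv), TfOH (cat.), MeCN, rt
Reagents that add atoms: N-chlorosuccinimide, O=C1CCC(=O)N1Cl
Why: Electrophilic aromatic chlorination; with C2 blocked by bromine the hydroxyl should direct to its para position C6, the position at which 3-hydroxybenzaldehyde itself is mainly halogenated.

Step 8
Reactants: 10 2-bromo-6-chloro-3-hydroxybenzaldehyde
Product: 11 2-bromo-6-chloro-3-isopropoxybenzaldehyde
Conditions: 2-bromopropane, K2CO3, DMF, 60 °C
Reagents that add atoms: 2-bromopropane, CC(C)Br
Why: Williamson ether synthesis on the only phenol present.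

Step 9
Reactants: 11 2-bromo-6-chloro-3-isopropoxybenzaldehyde; 12 (4-formyl-2-methoxyphenyl)boronic acid
Product: 13 6-chloro-2-(4-formyl-2-methoxyphenyl)-3-isopropoxybenzaldehyde
Conditions: Pd(PPh3)4, Na2CO3, DME/H2O, 85 °C
Reagents that add atoms: none
Why: Suzuki–Miyaura coupling; Pd(PPh3)4 should insert into the C–Br bond ortho to the formyl group and leave the C–Cl bond alone, forming the ring D–ring C bond.

Step 10
Reactants: 13 6-chloro-2-(4-formyl-2-methoxyphenyl)-3-isopropoxybenzaldehyde
Product: 14 2-(5-bromo-4-formyl-2-methoxyphenyl)-6-chloro-3-isopropoxybenzaldehyde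
Conditions: Br2 (1.05 equiv), NaOAc, AcOH, rt
Reagents that add atoms: bromine, BrBr
Why: Electrophilic aromatic bromination; the methoxy group directs para, to the position ortho to the ring C formyl group (as in the bromination of 3-methoxybenzaldehyde), while ring D is deactivated by a formyl group and a chlorine and offers only a hindered position ortho to isopropoxy.

Step 11
Reactants: 14 2-(5-bromo-4-formyl-2-methoxyphenyl)-6-chloro-3-isopropoxybenzaldehyde
Product: 15 6-chloro-2-[4-formyl-2-methoxy-5-(4,4,5,5-tetramethyl-1,3,2-dioxaborolan-2-yl)phenyl]-3-isopropoxybenzaldehyde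
Conditions: bis(pinacolato)diboron, PdCl2(dppf), KOAc, 1,4-dioxane, 90 °C
Reagents that add atoms: bis(pinacolato)diboron, CC1(C)OB(B2OC(C)(C)C(C)(C)O2)OC1(C)C
Why: Miyaura borylation of the aryl bromide; the aryl chloride should not be activated by PdCl2(dppf) under these conditions.

Step 12
Reactants: 8 4-chloro-6-formyl-2-(5-formyl-2-isopropoxyphenyl)-3-isopropoxyphenyl trifluoromethanesulfonate; 15 6-chloro-2-[4-formyl-2-methoxy-5-(4,4,5,5-tetramethyl-1,3,2-dioxaborolan-2-yl)phenyl]-3-isopropoxybenzaldehyde
Product: 16 5-chloro-2-[5-(3-chloro-2-formyl-6-isopropoxyphenyl)-2-formyl-4-methoxyphenyl]-3-(5-formyl-2-isopropoxyphenyl)-4-isopropoxybenzaldehyde (quateraryl tetraaldehyde, rings E–A–C–D)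
Conditions: PdCl2(dppf), K3PO4, 1,4-dioxane/H2O (10:1), 90 °C
Reagents that add atoms: none
Why: Suzuki–Miyaura coupling of an aryl triflate; the triflate ortho to a formyl group should add to zerovalent palladium much faster than either aryl chloride with a bisphosphine catalyst, so the ring A–ring C bond forms chemoselectively and completes the quateraryl.

Step 13
Reactants: 16 quateraryl tetraaldehyde
Product: 18 macrocyclic (Z)-stilbene tris(isopropyl ether), via phenanthrene dialdehyde 17 (not isolated)
Conditions: TiCl4, Zn, pyridine, THF, reflux; 16 added by syringe pump over 24 h (final ca. 1 mM)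
Reagents that add atoms: none
Why: Low-valent titanium from TiCl4 and Zn reduces the formyl groups to ketyl radicals, which pair to titanium pinacolates that lose both oxygens to titanium at reflux, leaving C=C bonds (McMurry coupling). The closest known reactions are the McMurry closure of biaryl-2,2'-dicarbaldehydes to phenanthrenes and the McMurry macrocyclisation of dialdehydes to the cis-stilbene bridges of macrocyclic bis(bibenzyl)s; here both run in one flask. Ring B closes first, as a six-membered ring, by coupling of the two formyl carbons ortho to the ring A–ring C bond, and aromatises to phenanthrene 17; the 12-membered ring then closes by coupling of the formyl carbons of rings D and E, which makes the ArCH=CHAr bond that becomes the ethano bridge. No stereocentre is formed, and the bridge alkene can only be Z inside a 12-membered ring. The step needs the right pairing and ring closure instead of chain growth: every other intramolecular pairing would give a meta- or para-bridged ring of 8 or 9 atoms and is ruled out by strain, and in 17 the parallel C4 and C6 exit bonds stack rings E and D so that their formyl carbons come within bonding distance, while slow addition keeps the concentration low. Rotation about the ring C–ring D bond, whose ortho groups are small, should be fast at reflux, so each rotamer of 17 can reach the arrangement with both formyl groups on the same face.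

Step 14
Reactants: 18 macrocyclic (Z)-stilbene tris(isopropyl ether)
Product: 19 tris(isopropyl ether) of the target (saturated ethano bridge)
Conditions: H2 (1 atm), 5% Pt/C (sulfided), EtOAc, rt
Reagents that add atoms: none
Why: Heterogeneous catalytic hydrogenation; the cis-stilbene double bond should be reduced under 1 atm of hydrogen, while sulfided platinum does not hydrogenolyse aryl chlorides and the phenanthrene C9–C10 bond stays aromatic.

Step 15
Reactants: 19 tris(isopropyl ether) of the target
Product: 20 target, CNP0310669.0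
Conditions: BCl3 (1 M in CH2Cl2), CH2Cl2, −20 °C to rt; then H2O
Reagents that add atoms: none
Why: Lewis-acid ether cleavage; BCl3 should remove the three secondary isopropyl groups (as 2-chloropropane) much faster than it attacks the aryl methyl ether, which has no neighbouring carbonyl to assist, so the three phenols are freed and the methoxy group is kept.

## Compound list

1 | 5-chloro-2,4-dihydroxybenzaldehyde | O=Cc1cc(Cl)c(O)cc1O | starting material
2 | 5-chloro-2-hydroxy-4-isopropoxybenzaldehyde | CC(C)Oc1cc(O)c(C=O)cc1Cl | intermediate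
3 | 5-chloro-2-hydroxy-3-iodo-4-isopropoxybenzaldehyde | CC(C)Oc1c(I)c(O)c(C=O)cc1Cl | intermediate
4 | 3-bromo-4-hydroxybenzaldehyde | O=Cc1ccc(O)c(Br)c1 | starting material
5 | 3-bromo-4-isopropoxybenzaldehyde | CC(C)Oc1ccc(C=O)cc1Br | intermediate
6 | 4-isopropoxy-3-(4,4,5,5-tetramethyl-1,3,2-dioxaborolan-2-yl)benzaldehyde | CC(C)Oc1ccc(C=O)cc1B1OC(C)(C)C(C)(C)O1 | intermediate
7 | 5-chloro-3-(5-formyl-2-isopropoxyphenyl)-2-hydroxy-4-isopropoxybenzaldehyde | O=Cc1cc(Cl)c(OC(C)C)c(-c2cc(C=O)ccc2OC(C)C)c1O | intermediate
8 | 4-chloro-6-formyl-2-(5-formyl-2-isopropoxyphenyl)-3-isopropoxyphenyl trifluoromethanesulfonate | O=Cc1cc(Cl)c(OC(C)C)c(-c2cc(C=O)ccc2OC(C)C)c1OS(=O)(=O)C(F)(F)F | intermediate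
9 | 2-bromo-3-hydroxybenzaldehyde | O=Cc1cccc(O)c1Br | starting material
10 | 2-bromo-6-chloro-3-hydroxybenzaldehyde | O=Cc1c(Cl)ccc(O)c1Br | intermediate
11 | 2-bromo-6-chloro-3-isopropoxybenzaldehyde | CC(C)Oc1ccc(Cl)c(C=O)c1Br | intermediate
12 | (4-formyl-2-methoxyphenyl)boronic acid | COc1cc(C=O)ccc1B(O)O | starting material
13 | 6-chloro-2-(4-formyl-2-methoxyphenyl)-3-isopropoxybenzaldehyde | COc1cc(C=O)ccc1-c1c(OC(C)C)ccc(Cl)c1C=O | intermediate
14 | 2-(5-bromo-4-formyl-2-methoxyphenyl)-6-chloro-3-isopropoxybenzaldehyde | COc1cc(C=O)c(Br)cc1-c1c(OC(C)C)ccc(Cl)c1C=O | intermediate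
15 | 6-chloro-2-[4-formyl-2-methoxy-5-(4,4,5,5-tetramethyl-1,3,2-dioxaborolan-2-yl)phenyl]-3-isopropoxybenzaldehyde | COc1cc(C=O)c(B2OC(C)(C)C(C)(C)O2)cc1-c1c(OC(C)C)ccc(Cl)c1C=O | intermediate
16 | 5-chloro-2-[5-(3-chloro-2-formyl-6-isopropoxyphenyl)-2-formyl-4-methoxyphenyl]-3-(5-formyl-2-isopropoxyphenyl)-4-isopropoxybenzaldehyde (quateraryl tetraaldehyde) | O=Cc1cc(Cl)c(OC(C)C)c(-c2cc(C=O)ccc2OC(C)C)c1-c1cc(-c2c(OC(C)C)ccc(Cl)c2C=O)c(OC)cc1C=O | intermediate
17 | 2-chloro-6-(3-chloro-2-formyl-6-isopropoxyphenyl)-4-(5-formyl-2-isopropoxyphenyl)-3-isopropoxy-7-methoxyphenanthrene (phenanthrene dialdehyde) | COc1cc2ccc3cc(Cl)c(OC(C)C)c(-c4cc(C=O)ccc4OC(C)C)c3c2cc1-c1c(OC(C)C)ccc(Cl)c1C=O | intermediate (not isolated)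
18 | macrocyclic (Z)-stilbene tris(isopropyl ether): 2-chloro-3-isopropoxy-7-methoxyphenanthrene with a 2-isopropoxyphenyl ring E on C4 and a 3-chloro-6-isopropoxyphenyl ring D on C6, C5 of ring E and C2 of ring D joined by a cis CH=CH bridge | COc1cc2ccc3cc(Cl)c(OC(C)C)c4c3c2cc1-c1c(OC(C)C)ccc(Cl)c1/C=C\c1ccc(OC(C)C)c-4c1 | intermediate
19 | tris(isopropyl ether) of the target: as 18 with a CH2–CH2 bridge | COc1cc2ccc3cc(Cl)c(OC(C)C)c4c3c2cc1-c1c(OC(C)C)ccc(Cl)c1CCc1ccc(OC(C)C)c-4c1 | intermediate
20 | CNP0310669.0: 2-chloro-3-hydroxy-7-methoxyphenanthrene with a 2-hydroxyphenyl ring E on C4 and a 3-chloro-6-hydroxyphenyl ring D on C6, C5 of ring E and C2 of ring D joined by a CH2–CH2 bridge | COc1cc2ccc3cc(Cl)c(O)c4c3c2cc1-c1c(O)ccc(Cl)c1CCc1ccc(O)c-4c1 | target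

## Step count and risks

Total step count: 15.
Longest linear sequence: 9 steps (from 9 through steps 7–15 to 20).

Three steps most likely to fail:

1. Step 13. What may go wrong: intermolecular carbonyl coupling (chain growth) outrunning closure of the 12-membered ring, or arrest of the bridge at the titanium pinacolate stage. Fallback: it sets out from 16 and changes the bond-forming event from carbonyl coupling to olefin metathesis. Fourfold Wittig methylenation (MePPh3Br, KOt-Bu, THF, 0 °C to rt) should give tetravinyl quateraryl F1. Twofold ring-closing metathesis with second-generation Grubbs catalyst, (H2IMes)(PCy3)Cl2Ru=CHPh, in dilute toluene at 80 °C under an argon sweep should first close the phenanthrene from the 2,2'-divinylbiaryl to divinyl phenanthrene F2 and then the cis bridge. Metathesis is reversible, so oligomers can return to the ring. The fallback comes back to the route at 18.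

2. Step 12. What may go wrong: slow transmetalation between two ortho-formyl, tri-ortho-substituted partners, with protodeboronation of the boronate and hydrolysis of the triflate taking over. Fallback: it sets out from 14 and 8 and replaces the boronate by a stannane. Stannylation of 14 (Me3SnSnMe3, Pd(PPh3)4, toluene, 100 °C) should give arylstannane F3. Copper-assisted Stille coupling of F3 with triflate 8 (Pd(PPh3)4, CuI, CsF, DMF, 50 °C) runs without aqueous base and should come back to the route at 16.

3. Step 10. What may go wrong: bromination on the wrong ring (ring D, ortho to isopropoxy) or twofold bromination. Fallback: it sets out from 8 and 11 and buys the bromine already in place, building the quateraryl linearly. Purchased 6-bromovanillin F4 is borylated (bis(pinacolato)diboron, PdCl2(dppf), KOAc, 1,4-dioxane, 90 °C) to phenol boronate F5. Suzuki coupling of F5 with triflate 8 (PdCl2(dppf), K3PO4, 1,4-dioxane/H2O) should give triaryl phenol F6. Triflation (Tf2O, pyridine, CH2Cl2) gives triaryl triflate F7, and Miyaura borylation gives triaryl boronate F8. Suzuki coupling of F8 with bromide 11 (Pd(PPh3)4, Na2CO3, DME/H2O) comes back to the route at 16, bypassing 13–15.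

## Further compounds

F1 | step 13 | tetravinyl quateraryl (16 with each formyl group replaced by vinyl) | C=Cc1cc(Cl)c(OC(C)C)c(-c2cc(C=C)ccc2OC(C)C)c1-c1cc(-c2c(OC(C)C)ccc(Cl)c2C=C)c(OC)cc1C=C
F2 | step 13 | divinyl phenanthrene (17 with each formyl group replaced by vinyl) | COc1cc2ccc3cc(Cl)c(OC(C)C)c(-c4cc(C=C)ccc4OC(C)C)c3c2cc1-c1c(OC(C)C)ccc(Cl)c1C=C
F3 | step 12 | 6-chloro-2-[4-formyl-2-methoxy-5-(trimethylstannyl)phenyl]-3-isopropoxybenzaldehyde (arylstannane) | COc1cc(C=O)c([Sn](C)(C)C)cc1-c1c(OC(C)C)ccc(Cl)c1C=O
F4 | step 10 | 6-bromovanillin (2-bromo-4-hydroxy-5-methoxybenzaldehyde) | COc1cc(C=O)c(Br)cc1O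
F5 | step 10 | 4-hydroxy-5-methoxy-2-(4,4,5,5-tetramethyl-1,3,2-dioxaborolan-2-yl)benzaldehyde (phenol boronate) | COc1cc(C=O)c(B2OC(C)(C)C(C)(C)O2)cc1O
F6 | step 10 | 5-chloro-2-(2-formyl-5-hydroxy-4-methoxyphenyl)-3-(5-formyl-2-isopropoxyphenyl)-4-isopropoxybenzaldehyde (triaryl phenol) | O=Cc1cc(Cl)c(OC(C)C)c(-c2cc(C=O)ccc2OC(C)C)c1-c1cc(O)c(OC)cc1C=O
F7 | step 10 | triaryl triflate (F6 with the phenol as its trifluoromethanesulfonate) | O=Cc1cc(Cl)c(OC(C)C)c(-c2cc(C=O)ccc2OC(C)C)c1-c1cc(OS(=O)(=O)C(F)(F)F)c(OC)cc1C=O
F8 | step 10 | triaryl boronate (F7 with the triflate replaced by the pinacol boronate) | O=Cc1cc(Cl)c(OC(C)C)c(-c2cc(C=O)ccc2OC(C)C)c1-c1cc(B2OC(C)(C)C(C)(C)O2)c(OC)cc1C=O
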